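Ask of each given number how far the top of ring moves if that number is off.

| flask | starting material | protic impurity | solid activator | remark | time |
|---|---|---|---|---|---|
| alder | 2.5 mM | 0.10 mM | 0.90 equiv | run made earlier |  |
| maple | 10 mM | 0.10 mM | 0.90 equiv | run made earlier |  |
| ash | 5 mM | 0.10 mM | 0.45 equiv | run made earlier |  |
| flask | 5.0 mM | 0.100 mM | 0.900 equiv |  | 20 min |

| run | time / min | ring / % |
|---|---|---|
| alder | 1.50 | 4.3 |
| alder | 2.50 | 10.8 |
| alder | 4.00 | 16.5 |
| alder | 5.00 | 17.4 |
| alder | 8.00 | 16.9 |
| alder | 12.0 | 16.8 |
| maple | 1.50 | 3.3 |
| maple | 2.50 | 5.8 |
| maple | 4.00 | 9.4 |
| maple | 5.00 | 10.8 |
| maple | 8.00 | 11.0 |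
| maple | 12.0 | 9.7 |
| ash | 1.50 | 4.5 |
| ash | 2.50 | 9.8 |
| ash | 4.00 | 12.9 |
| ash | 8.00 | 14.2 |
| ash | 12.0 | 14.6 |

(each reading ± 0.5 percentage points)

* the best time, 20 min at the latest, for ring
* the amount of ring, in percent of the starting material charged, at that time

- at the start none of the solid activator is in solution

The protic impurity stands at 2.00% of the charge, and I let it go. Time near the top moves little: alder falls 0.6 percentage points from 5.00 min to 12.0 min, against a scatter of 0.5 points. Ash, with half the flask's solid activator on the flask's charge, still reads 14.6%. The charge of starting material moves it most, from a top reading of 17.4% in alder to 11.0% in maple, so that is the number to know well.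

Suppose ring closure competes with a rival step that needs a second molecule of starting material: when I divide the rival's rate by the closure's rate, time drops out, and the ratio rises in step with the starting material present at that moment. The readings give me no such rates, so as a working stand-in I take the charge of starting material divided by the top ring reading, which I call charge per ring, and I assume it is a straight line in the charge. It is not the starting material spent per ring, since the charge also counts whatever stays unreacted at the top. Alder reads 5.75 and maple 9.09. The flask lies a third of the way between them, which gives 6.86, its charge per ring. So I expect 14.6% at about 6.00 min, the same third of the way between the two top times.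

The forecast, lower than my figure, says 14% at 6 min, holding that “The ring plateaus after about 5 min in every run”.

The flask gives 14.4% at 6.21 min.

    starting material + protic impurity → quenched substrate (k = 81.6 /M/s)
    activator + ring → over-reaction product (k = 4.82 /M/s)
    starting material + activator → activated form (k = 1.90 /M/s)
    activated form → ring (k = 0.0342 /s)
    starting material + activated form → open dimer (k = 3.79 /M/s)
    solid activator ⇌ activator, rate k6*(cs6 - [activator]) while solid is left; crystals form when [activator] > cs6 (solubility = 4.00 mM, k = 0.00569 /s)

Take the neighbour flask, charged like this one except for 0.360 equiv of solid activator. Its starting material charge is the flask's, so my charge per ring stays 6.86, which says 14.6%. The neighbour gives 13.7%, a charge per ring of 7.30. Activator is the limiting reagent in the neighbour: at 20.0 min dissolved activator stands at 5.41 × 10⁻⁵ mM, solid activator at 0%, and 60.1% of the starting material remains.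

The numbers in the tables are calculated with constants of no real substance, and the scatter is random.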